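**Retrosynthetic overview**
- Feature: the plan rests on the C2–C3 bond of the dihydrofuran ring (O1–C2–C3–C3a–C7a). C3 is a secondary benzylic alcohol carbon on C3a. C2 is an allylic ether carbon on O1 whose alkene is 1,1-disubstituted. Together they form a homoallylic alcohol, which a carbonyl allylation can make if the allyl unit hangs on the phenol oxygen and the carbonyl is the neighbouring formyl group.
- Disconnections, last bond first: the C3–O acyl bond (angelic acid); the CH3–C bond of the isopropenyl group (methylation of an alkenyl boronate); C2–C3 together with the C–B bond (copper-boryl addition to an aryl allenyl ether, captured by the ortho aldehyde).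
- The allenyl ether comes from the propargyl ether by base isomerisation, run with both carbonyl groups masked as dimethyl acetals. The acetyl group is placed at C5 by iodination and Stille coupling of 2-hydroxy-3,4-dimethoxybenzaldehyde.
- Ring order: the benzene ring is bought complete, and the dihydrofuran ring is the only ring made, in the key step.

Key step: step 7

Assumption: which enantiomer of Ph-BPE leads to the (2R,3R) series cannot be derived for this new substrate class; both are equally available, and the one that delivers this series is taken once the first run shows the sense.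

Step 1
Reactants: 1 2-hydroxy-3,4-dimethoxybenzaldehyde
Product: 2 2-hydroxy-5-iodo-3,4-dimethoxybenzaldehyde
Conditions: NIS (1.05 equiv), TFA (10 mol %), MeCN, 0 °C to rt
Reagents that add atoms: N-iodosuccinimide O=C1CCC(=O)N1I
Why: Electrophilic aromatic iodination should go only to C5, which is para to the free phenol, ortho to the C4 methoxy group and meta to the formyl group, so the site of the later acetyl group is fixed by three concordant directing effects instead of by an uncertain Friedel–Crafts or Fries acetylation of a dimethoxyphenol.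

Step 2
Reactants: 2 2-hydroxy-5-iodo-3,4-dimethoxybenzaldehyde; 3 tributyl(1-ethoxyethenyl)stannane
Product: 5 5-acetyl-2-hydroxy-3,4-dimethoxybenzaldehyde, via aryl enol ether 4 (not isolated)
Conditions: PdCl2(PPh3)2 (5 mol %), 3 (1.3 equiv), 1,4-dioxane, 90 °C; then 1 M HCl, THF, rt
Reagents that add atoms: water O (supplies the ketone oxygen when 4 is hydrolysed)
Why: Migita–Kosugi–Stille coupling with the acetyl-anion equivalent 3 runs without base and therefore spares the salicylaldehyde unit, and dilute acid then hydrolyses the aryl enol ether 4 to the methyl ketone.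

Step 3
Reactants: 5 5-acetyl-2-hydroxy-3,4-dimethoxybenzaldehyde; 6 propargyl bromide
Product: 7 5-acetyl-3,4-dimethoxy-2-(prop-2-yn-1-yloxy)benzaldehyde
Conditions: 6 (1.3 equiv), K2CO3 (1.5 equiv), DMF, rt
Reagents that add atoms: none
Why: Williamson ether synthesis on the acidic phenol, in which carbonate at room temperature is too weak a base to start an aldol condensation between the acetyl and formyl groups.

Step 4
Reactants: 7 5-acetyl-3,4-dimethoxy-2-(prop-2-yn-1-yloxy)benzaldehyde
Product: 8 1-(dimethoxymethyl)-5-(1,1-dimethoxyethyl)-3,4-dimethoxy-2-(prop-2-yn-1-yloxy)benzene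
Conditions: HC(OMe)3 (6 equiv), p-TsOH·H2O (5 mol %), MeOH, 40 °C; Et3N quench
Reagents that add atoms: trimethyl orthoformate COC(OC)OC; methanol CO
Why: Acid-catalysed acetalisation driven by the orthoester masks both carbonyl groups, which is needed because the alkoxide of step 5 would otherwise set off Claisen–Schmidt condensation of the methyl ketone with the aldehyde and let the propargylic anion add to the neighbouring formyl group.

Step 5
Reactants: 8 1-(dimethoxymethyl)-5-(1,1-dimethoxyethyl)-3,4-dimethoxy-2-(prop-2-yn-1-yloxy)benzene
Product: 9 1-(dimethoxymethyl)-5-(1,1-dimethoxyethyl)-3,4-dimethoxy-2-(propa-1,2-dien-1-yloxy)benzene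
Conditions: KOtBu (0.3 equiv), THF, 0 °C to rt
Reagents that add atoms: none
Why: Base-catalysed propargyl–allenyl prototropic isomerisation, the standard entry to aryloxyallenes, now meets a substrate without any electrophilic or enolisable group and should stop at the allene with catalytic base at or below room temperature.

Step 6
Reactants: 9 1-(dimethoxymethyl)-5-(1,1-dimethoxyethyl)-3,4-dimethoxy-2-(propa-1,2-dien-1-yloxy)benzene
Product: 10 1-[5-formyl-2,3-dimethoxy-4-(propa-1,2-dien-1-yloxy)phenyl]ethanone
Conditions: PPTS (10 mol %), acetone–H2O 10:1, 0 °C to rt; NaHCO3 quench; Et3N-washed silica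
Reagents that add atoms: water O
Why: Specific-acid-catalysed acetal hydrolysis, in which ionisation of a benzylic dimethyl acetal or ketal to its alkoxyaryl-stabilised oxocarbenium ion is faster by orders of magnitude than carbon protonation of an aryl enol ether type allene, so a buffered pyridinium acid should free both carbonyl groups and leave the allenyl ether intact.

Step 7
Reactants: 10 1-[5-formyl-2,3-dimethoxy-4-(propa-1,2-dien-1-yloxy)phenyl]ethanone; 11 bis(pinacolato)diboron
Product: 13 1-[(2R,3R)-3-hydroxy-6,7-dimethoxy-2-[1-(4,4,5,5-tetramethyl-1,3,2-dioxaborolan-2-yl)ethenyl]-2,3-dihydro-1-benzofuran-5-yl]ethanone (cis), via O-boryl ether 12 (not isolated)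
Conditions: CuCl (5 mol %), Ph-BPE (6 mol %, whichever enantiomer leads to the 2R,3R series), NaOtBu (10 mol %), 11 (1.2 equiv), THF, rt, 30 min; 10 added over 1 h at 0 °C; aq NH4Cl work-up
Reagents that add atoms: none
Why: Proposed new method: NaOtBu turns CuCl and the bisphosphine (L) into LCu–OtBu, σ-bond metathesis with 11 gives LCu–Bpin, and this adds syn across the unsubstituted C=C of the allenyl ether from the side remote from the aryloxy group with boron going to the central carbon, which gives a (Z)-3-aryloxy-2-borylallylcopper that carries copper on CH2. The closest known reaction types are the CuCl/bisphosphine three-component coupling of monosubstituted allenes with B2pin2 and aldehydes or ketones and the borylative cyclisation of carbon-tethered allenyl ketones, whereas an allene tied to the carbonyl arene through its own oxygen substituent has not been shown. With copper bound to the formyl oxygen the allyl unit reacts at its γ-carbon, the one bonded to O1, through a closed six-membered chair, so the C2–C3 bond forms and the dihydrofuran ring closes in a 5-exo-trig mode, after which 11 converts the copper alkoxide into boric ester 12 and regenerates LCu–Bpin. C2 and C3 arise in the same event: their relative configuration follows from the (Z) enol-ether geometry, which puts O1 axial and the aryl carbon C3a equatorial in the chair and thus maps onto the syn adduct, that is the cis ring, and their absolute configuration follows from the twofold-symmetric bisphospholane on copper, which decides which face of the allyl unit meets which face of the aldehyde. The step needs Cu–Bpin to choose the allene over both carbonyl groups, as it does in the intermolecular couplings, and the allylcopper to choose the aldehyde over the ketone, which the substrate secures because only the formyl group is ortho to O1 and within reach of a five-membered closure while the acetyl group is para to O1 and could react only between molecules (slow addition of 10 keeps that pathway down). Loss of aryloxide cannot compete, since in neither σ-allyl form does copper stand β to the C–O bond.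

Step 8
Reactants: 13 1-[(2R,3R)-3-hydroxy-6,7-dimethoxy-2-[1-(4,4,5,5-tetramethyl-1,3,2-dioxaborolan-2-yl)ethenyl]-2,3-dihydro-1-benzofuran-5-yl]ethanone; 14 iodomethane
Product: 15 1-[(2R,3R)-3-hydroxy-6,7-dimethoxy-2-(prop-1-en-2-yl)-2,3-dihydro-1-benzofuran-5-yl]ethanone
Conditions: Pd2(dba)3 (2.5 mol %), P(o-tolyl)3 (10 mol %), K2CO3 (2 equiv), 14 (3 equiv), DMF–H2O 9:1, 50 °C, sealed tube
Reagents that add atoms: none
Why: Suzuki–Miyaura methylation of an alkenyl pinacol boronate with iodomethane is a known coupling, the bulky P(o-tolyl)3 resists quaternisation by MeI better than PPh3, carbonate is too weak to methylate the carbinol or the ketone, excess MeI keeps zerovalent palladium from ionising the allylic C2–O1 bond, and neither stereocentre is touched.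

Step 9
Reactants: 15 1-[(2R,3R)-3-hydroxy-6,7-dimethoxy-2-(prop-1-en-2-yl)-2,3-dihydro-1-benzofuran-5-yl]ethanone; 16 angelic acid
Product: 18 (2R,3R)-5-acetyl-6,7-dimethoxy-2-(prop-1-en-2-yl)-2,3-dihydro-1-benzofuran-3-yl (2Z)-2-methylbut-2-enoate (target CNP0113631.1), via mixed anhydride 17 (not isolated)
Conditions: 16 (2 equiv), 2,4,6-trichlorobenzoyl chloride (2 equiv), Et3N (4 equiv), toluene, rt, 1 h; then 15, 75 °C; no DMAP
Reagents that add atoms: 2,4,6-trichlorobenzoyl chloride O=C(Cl)c1c(Cl)cc(Cl)cc1Cl (its aroyl group is held only in 17 and leaves again)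
Why: Yamaguchi-type mixed-anhydride esterification, in which the carbinol attacks the open angeloyl carbonyl of 17 while the carbonyl flanked by two ortho chlorines is shielded, the absence of a nucleophilic catalyst avoids the conjugate addition–elimination that turns angelate (Z) into tiglate (E), and the C3–O bond is never broken so that (2R,3R) is kept.

**Compound list**
1 | 2-hydroxy-3,4-dimethoxybenzaldehyde | O=Cc1ccc(OC)c(OC)c1O | starting material
2 | 2-hydroxy-5-iodo-3,4-dimethoxybenzaldehyde | O=Cc1cc(I)c(OC)c(OC)c1O | intermediate
3 | tributyl(1-ethoxyethenyl)stannane | C=C(OCC)[Sn](CCCC)(CCCC)CCCC | starting material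
4 | 5-(1-ethoxyethenyl)-2-hydroxy-3,4-dimethoxybenzaldehyde | C=C(OCC)c1cc(C=O)c(O)c(OC)c1OC | intermediate
5 | 5-acetyl-2-hydroxy-3,4-dimethoxybenzaldehyde | CC(=O)c1cc(C=O)c(O)c(OC)c1OC | intermediate
6 | propargyl bromide (3-bromoprop-1-yne) | C#CCBr | starting material
7 | 5-acetyl-3,4-dimethoxy-2-(prop-2-yn-1-yloxy)benzaldehyde | CC(=O)c1cc(C=O)c(OCC#C)c(OC)c1OC | intermediate
8 | 1-(dimethoxymethyl)-5-(1,1-dimethoxyethyl)-3,4-dimethoxy-2-(prop-2-yn-1-yloxy)benzene | COC(OC)c1cc(C(C)(OC)OC)c(OC)c(OC)c1OCC#C | intermediate
9 | 1-(dimethoxymethyl)-5-(1,1-dimethoxyethyl)-3,4-dimethoxy-2-(propa-1,2-dien-1-yloxy)benzene | COC(OC)c1cc(C(C)(OC)OC)c(OC)c(OC)c1OC=C=C | intermediate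
10 | 1-[5-formyl-2,3-dimethoxy-4-(propa-1,2-dien-1-yloxy)phenyl]ethanone | C=C=COc1c(C=O)cc(C(C)=O)c(OC)c1OC | intermediate
11 | bis(pinacolato)diboron | CC1(C)OB(OC1(C)C)B2OC(C)(C)C(C)(C)O2 | starting material
12 | 1-[(2R,3R)-6,7-dimethoxy-3-[(4,4,5,5-tetramethyl-1,3,2-dioxaborolan-2-yl)oxy]-2-[1-(4,4,5,5-tetramethyl-1,3,2-dioxaborolan-2-yl)ethenyl]-2,3-dihydro-1-benzofuran-5-yl]ethanone | C=C(B2OC(C)(C)C(C)(C)O2)[C@H]1Oc3c(cc(C(C)=O)c(OC)c3OC)[C@H]1OB4OC(C)(C)C(C)(C)O4 | intermediate
13 | 1-[(2R,3R)-3-hydroxy-6,7-dimethoxy-2-[1-(4,4,5,5-tetramethyl-1,3,2-dioxaborolan-2-yl)ethenyl]-2,3-dihydro-1-benzofuran-5-yl]ethanone | C=C(B2OC(C)(C)C(C)(C)O2)[C@H]1Oc3c(cc(C(C)=O)c(OC)c3OC)[C@H]1O | intermediate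
14 | iodomethane | CI | starting material
15 | 1-[(2R,3R)-3-hydroxy-6,7-dimethoxy-2-(prop-1-en-2-yl)-2,3-dihydro-1-benzofuran-5-yl]ethanone | C=C(C)[C@H]1Oc2c(cc(C(C)=O)c(OC)c2OC)[C@H]1O | intermediate
16 | angelic acid, (2Z)-2-methylbut-2-enoic acid | C/C=C(/C)C(=O)O | starting material
17 | (2Z)-2-methylbut-2-enoic 2,4,6-trichlorobenzoic anhydride | C/C=C(/C)C(=O)OC(=O)c1c(Cl)cc(Cl)cc1Cl | intermediate
18 | (2R,3R)-5-acetyl-6,7-dimethoxy-2-(prop-1-en-2-yl)-2,3-dihydro-1-benzofuran-3-yl (2Z)-2-methylbut-2-enoate | C=C(C)[C@H]1Oc2c(cc(C(C)=O)c(OC)c2OC)[C@H]1OC(=O)/C(C)=C\C | target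

Total step count: 9. Longest linear sequence: 9 steps (1 to 18).

**Steps most likely to fail**

**Step 7.**
- What may go wrong: boryl transfer to the formyl group before the allene is engaged; borylcupration of the oxygen-substituted allene in the opposite regiochemical sense; E/Z equilibration of the allylcopper that erodes the cis preference; poor facial discrimination by the ligand.
- The fallback sets out from 9 and comes back at 13. It separates the two events and uses only established reaction types.
- Masked allenyl ether 9 is diborated with 11 (Pd(dba)2 with 3-iodo-2-methylcyclohex-2-en-1-one as co-catalyst, toluene, 80 °C). This is a known allene diboration that places one boron on the central carbon and the other on the unsubstituted terminus with (Z) geometry. It should give the allyl/alkenyl bis(boronate) F1.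
- LiBF4 in wet MeCN removes both acetals. The freed keto aldehyde F2 holds a (Z)-γ-aryloxyallylboronate beside the formyl group and should close at once by uncatalysed intramolecular allylboration through a chair. This is the known behaviour of (Z)-γ-alkoxyallylboronates (syn adducts) and of tethered allylboronates unmasked in this way (cis rings).
- The closure gives racemic boric ester, 12 and its (2S,3S) enantiomer F3. Aqueous work-up then gives racemic cis alcohol, 13 and its (2S,3S) enantiomer F4.
- Acylative kinetic resolution of the benzylic alcohol follows (isobutyric anhydride, iPr2NEt, the enantiomer of benzotetramisole that acylates the (2S,3S) alcohol, CHCl3, 0 °C). It turns F4 into the isobutyrate F5 and leaves 13, which is separated by chromatography.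

**Step 8.**
- What may go wrong: slow transmetalation with competing protodeboronation; ionisation of the allylic C2–O1 bond by zerovalent palladium, with epimerisation at C2 or ring opening.
- The fallback sets out from 13 and comes back at 15. It reverses the polarity of the coupling.
- Bromine (1.0 equiv, CH2Cl2, −78 °C) adds to the alkenyl boronate to give the vicinal dibromide F6.
- NaOMe in MeOH then triggers the known elimination of boron and the β-bromide to give the alkenyl bromide F7.
- Negishi coupling (Me2Zn, PdCl2(dppf), THF, 40 °C) installs the methyl group. The first equivalent of Me2Zn only deprotonates the carbinol.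
- Oxidative addition into the alkenyl bromide should outrun any attack of palladium on the allylic ether, and Me2Zn leaves the aryl ketone alone.

**Step 9.**
- What may go wrong: sluggish acylation of the hindered cis carbinol at the temperature needed; Z-to-E isomerisation of the activated acid; heat- or acid-induced loss of water across C2–C3 towards the aromatic benzofuran.
- The fallback sets out from 15 and comes back at 18. It builds the Z-alkene on the ester instead of carrying it through the acylation.
- Carbodiimide esterification (EDC·HCl, DMAP, CH2Cl2, 0 °C to rt) with saturated 2-[bis(2,2,2-trifluoroethoxy)phosphoryl]propanoic acid gives the phosphonopropionate F8. This acid has no double bond to isomerise and reacts at low temperature.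
- Still–Gennari olefination (KN(SiMe3)2, 18-crown-6, THF, −78 °C, then acetaldehyde) should then give the (Z)-2-methylbut-2-enoate 18. The phosphonate C–H is far more acidic than the acetyl group, so one equivalent of base is taken up there.

**Further compounds**
F1 | step 7 | 2-{[(1Z)-2,3-bis(4,4,5,5-tetramethyl-1,3,2-dioxaborolan-2-yl)prop-1-en-1-yl]oxy}-1-(dimethoxymethyl)-5-(1,1-dimethoxyethyl)-3,4-dimethoxybenzene | COC(OC)c1cc(C(C)(OC)OC)c(OC)c(OC)c1O/C=C(\CB2OC(C)(C)C(C)(C)O2)B3OC(C)(C)C(C)(C)O3
F2 | step 7 | 1-[4-{[(1Z)-2,3-bis(4,4,5,5-tetramethyl-1,3,2-dioxaborolan-2-yl)prop-1-en-1-yl]oxy}-5-formyl-2,3-dimethoxyphenyl]ethanone | CC(=O)c1cc(C=O)c(O/C=C(\CB2OC(C)(C)C(C)(C)O2)B3OC(C)(C)C(C)(C)O3)c(OC)c1OC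
F3 | step 7 | (2S,3S) enantiomer of 12 | C=C(B2OC(C)(C)C(C)(C)O2)[C@@H]1Oc3c(cc(C(C)=O)c(OC)c3OC)[C@@H]1OB4OC(C)(C)C(C)(C)O4
F4 | step 7 | (2S,3S) enantiomer of 13 | C=C(B2OC(C)(C)C(C)(C)O2)[C@@H]1Oc3c(cc(C(C)=O)c(OC)c3OC)[C@@H]1O
F5 | step 7 | (2S,3S)-5-acetyl-6,7-dimethoxy-2-[1-(4,4,5,5-tetramethyl-1,3,2-dioxaborolan-2-yl)ethenyl]-2,3-dihydro-1-benzofuran-3-yl 2-methylpropanoate | C=C(B2OC(C)(C)C(C)(C)O2)[C@@H]1Oc3c(cc(C(C)=O)c(OC)c3OC)[C@@H]1OC(=O)C(C)C
F6 | step 8 | vicinal dibromide of 13, 2-[1,2-dibromo-1-(4,4,5,5-tetramethyl-1,3,2-dioxaborolan-2-yl)ethyl] side chain, ring stereocentres as in 13, new carbon a mixture | BrCC(Br)(B2OC(C)(C)C(C)(C)O2)[C@H]1Oc3c(cc(C(C)=O)c(OC)c3OC)[C@H]1O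
F7 | step 8 | 1-[(2S,3R)-2-(1-bromoethenyl)-3-hydroxy-6,7-dimethoxy-2,3-dihydro-1-benzofuran-5-yl]ethanone (same spatial arrangement as 13; the C2 descriptor changes by priority only) | C=C(Br)[C@H]1Oc2c(cc(C(C)=O)c(OC)c2OC)[C@H]1O
F8 | step 9 | (2R,3R)-5-acetyl-6,7-dimethoxy-2-(prop-1-en-2-yl)-2,3-dihydro-1-benzofuran-3-yl 2-[bis(2,2,2-trifluoroethoxy)phosphoryl]propanoate (epimers at the phosphonate carbon) | C=C(C)[C@H]1Oc2c(cc(C(C)=O)c(OC)c2OC)[C@H]1OC(=O)C(C)P(=O)(OCC(F)(F)F)OCC(F)(F)F
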